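**Retrosynthetic overview**
- Feature: in ring C the carbonyl carbon C4 stands alone between C4a of ring A and the C3=C2 pair that carries ring B, and O1 sits on C8a, ortho to C4a. Ring C therefore splits into an ortho-iodophenol (C4a–I, C8a–OH), carbon monoxide (C4) and an arylacetylene (C3, C2, ring B).
- Disconnections, backwards: the four O-benzyl groups (hydrogenolysis); the C3–OH (C3 lithiation, borylation and oxidation of the flavone); bonds C4a–C4, C4–C3 and O1–C2 (one palladium-catalysed carbonylative annulation); C4a–I (iodination ortho to the free phenol).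
- The (R) centre on the C8 side chain is set before ring C exists, by hydroxyl-directed asymmetric hydrogenation of a 1,1-diarylethene. This alkene is built from 2-hydroxy-4,6-bis(benzyloxy)acetophenone and a syringyl Grignard reagent; the acetyl C=O carbon ends up as the stereocentre and the hydrogen-bonded OH as O1.
- Ring order: ring A, ring B and the syringyl ring are bought; ring C is the only ring formed.

Key step: step 7

Assumption: no reliable model predicts the sense of induction of the directed hydrogenation for this substrate, so the ligand antipode for step 4 is not specified. Both antipodes are commercial. The one that gives the (R) product is fixed in a pilot run, and the configuration is read from anomalous-dispersion X-ray analysis of the derived iodophenol.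

**Step 1**
Reactants: 1 2,4,6-trihydroxyacetophenone
Product: 2 1-[2,4-bis(benzyloxy)-6-hydroxyphenyl]ethan-1-one
Conditions: BnBr (2.1 equiv), K2CO3 (2.2 equiv), DMF, 60 °C
Reagents that add atoms: benzyl bromide, BrCc1ccccc1
Why: Williamson etherification in which the 4-OH and one ortho-OH are alkylated, whereas the last ortho-OH is held in a strong hydrogen bond to the acetyl oxygen and stays free when only two equivalents of benzyl bromide are offered.

**Step 2**
Reactants: 3 4-bromo-2,6-dimethoxyphenol
Product: 4 2-(benzyloxy)-5-bromo-1,3-dimethoxybenzene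
Conditions: BnBr (1.1 equiv), K2CO3 (1.5 equiv), DMF, 50 °C
Reagents that add atoms: benzyl bromide, BrCc1ccccc1
Why: Williamson etherification of the only phenol, which removes the acidic proton ahead of Grignard formation and installs a group that falls in the final hydrogenolysis.

**Step 3**
Reactants: 2 1-[2,4-bis(benzyloxy)-6-hydroxyphenyl]ethan-1-one; 4 2-(benzyloxy)-5-bromo-1,3-dimethoxybenzene (2.5 equiv)
Product: 7 3,5-bis(benzyloxy)-2-{1-[4-(benzyloxy)-3,5-dimethoxyphenyl]ethenyl}phenol, via aryl Grignard reagent 5 (not isolated), via tertiary carbinol 6 (not isolated)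
Conditions: 4, Mg turnings, THF, reflux; then 2, LaCl3·2LiCl (1 equiv), THF, 0 °C → rt; 1 M HCl, 0 °C; crude carbinol, PPTS (5 mol %), toluene, 50 °C
Reagents that add atoms: magnesium, [Mg] (stays only in intermediate 5)
Why: Grignard addition to a 2-hydroxyaryl methyl ketone followed by acid-catalysed E1 dehydration: the first equivalent of 5 only deprotonates the chelated phenol, the second adds to the carbonyl group, which the oxophilic lanthanum salt activates while holding back enolisation, and the doubly benzylic, alkoxy-stabilised carbinol 6 loses water under acid mild enough to limit cationic dimerisation of 7.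

**Step 4**
Reactants: 7 3,5-bis(benzyloxy)-2-{1-[4-(benzyloxy)-3,5-dimethoxyphenyl]ethenyl}phenol
Product: 8 (R)-3,5-bis(benzyloxy)-2-{1-[4-(benzyloxy)-3,5-dimethoxyphenyl]ethyl}phenol
Conditions: [Rh(cod)2]BF4 (2 mol %), 1-[2-(diphenylphosphino)ferrocenyl]ethyldicyclohexylphosphine (Josiphos, 2.2 mol %; antipode giving the (R) product, as fixed by the pilot run), H2 (20 bar), CH2Cl2–MeOH 1:1, rt
Reagents that add atoms: none
Why: Hydroxyl-directed asymmetric hydrogenation, a reaction type known for 2-(1-arylvinyl)phenols: the phenolic oxygen and the C=C bond bind the cationic rhodium bisphosphine as a chelate, which is possible only from the alkene face on which the OH of the twisted ring A lies, so the chiral ligand chooses between the two rapidly interconverting twist conformers of 7 and hydrogen is delivered to the face that sets the (R) centre, while the homogeneous rhodium catalyst leaves the three benzyl ethers intact.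

**Step 5**
Reactants: 8 (R)-3,5-bis(benzyloxy)-2-{1-[4-(benzyloxy)-3,5-dimethoxyphenyl]ethyl}phenol
Product: 9 (R)-3,5-bis(benzyloxy)-2-iodo-6-{1-[4-(benzyloxy)-3,5-dimethoxyphenyl]ethyl}phenol
Conditions: NIS (1.0 equiv), CH2Cl2, −40 → 0 °C, dark
Reagents that add atoms: N-iodosuccinimide, O=C1CCC(=O)N1I
Why: Electrophilic aromatic iodination of the phloroglucinol-type ring A, by far the most electron-rich ring: of its two free positions the one between OH and OBn (the future C4a) is open and can take iodine from hydroxyl-bound NIS, whereas the one between the two benzyloxy groups (the future C6) is screened, all the more because the 1-arylethyl group turns the neighbouring benzyl group over it, a preference that parallels the 3-iodination of 2-hydroxy-4,6-dialkoxyacetophenones and the 8-halogenation of perbenzylated catechins.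

**Step 6**
Reactants: 10 4-(benzyloxy)-3-methoxybenzaldehyde (O-benzylvanillin)
Product: 11 1-(benzyloxy)-4-ethynyl-2-methoxybenzene
Conditions: dimethyl (1-diazo-2-oxopropyl)phosphonate (1.2 equiv), K2CO3 (2 equiv), MeOH–THF, rt
Reagents that add atoms: dimethyl (1-diazo-2-oxopropyl)phosphonate, COP(=O)(OC)C(=[N+]=[N-])C(C)=O
Why: Seyferth–Gilbert homologation in its Ohira–Bestmann form: methanolysis of the acetyl group frees the diazomethylphosphonate anion, which olefinates the aldehyde, and the diazoalkene loses nitrogen and rearranges by a 1,2-hydride shift to the terminal alkyne under conditions that leave the benzyl ether alone.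

**Step 7**
Reactants: 9 (R)-3,5-bis(benzyloxy)-2-iodo-6-{1-[4-(benzyloxy)-3,5-dimethoxyphenyl]ethyl}phenol; 11 1-(benzyloxy)-4-ethynyl-2-methoxybenzene (1.5 equiv); 12 carbon monoxide
Product: 15 (R)-5,7-bis(benzyloxy)-2-[4-(benzyloxy)-3-methoxyphenyl]-8-{1-[4-(benzyloxy)-3,5-dimethoxyphenyl]ethyl}-4H-chromen-4-one, via ynone 13 (not isolated), via enaminone 14 (not isolated)
Conditions: PdCl2(PPh3)2 (5 mol %), CO (20 bar), Et2NH, 120 °C, autoclave, no copper salt
Reagents that add atoms: carbon monoxide (compound 12), [C-]#[O+]; diethylamine, CCNCC (its atoms stand only in intermediate 14)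
Why: PdCl2(PPh3)2 is reduced in the amine to zerovalent palladium, which inserts into the C–I bond of 9; CO insertion gives the aroylpalladium iodide, and amine-assisted transfer of the acetylide of 11 followed by reductive elimination gives ynone 13 (bonds C4a–C4 and C4–C3). Diethylamine then adds to C2 of the ynone to give enaminone 14, and the C8a hydroxyl replaces the amine by addition–elimination (bond O1–C2), which closes ring C in a six-membered, formally 6-endo mode. The closest known reaction type is the palladium-catalysed carbonylative coupling of ortho-iodophenols with terminal arylacetylenes in secondary amines, which gives flavones. No stereocentre is formed, and the existing one, a non-acidic diarylmethine C–H, is not touched by amine, CO or palladium. Three selectivities are needed: carbonylative over direct alkynylation (secured by CO pressure, the absence of copper and the two ortho substituents on the arylpalladium, which favour CO insertion), six- over five-membered closure (secured by the enaminone, whose C2 is the only electrophilic carbon left, so the 5-exo path to the aurone is shut), and the 8- over the 6-substituted flavone (secured by the substrate, since of the two oxygens flanking iodine only the one beside the 1-arylethyl group is free). Capture of the aroylpalladium by diethylamine is the main competitor, and the flanking OH and OBn groups should hinder the branched amine more than the rod-shaped acetylide.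

**Step 8**
Reactants: 15 (R)-5,7-bis(benzyloxy)-2-[4-(benzyloxy)-3-methoxyphenyl]-8-{1-[4-(benzyloxy)-3,5-dimethoxyphenyl]ethyl}-4H-chromen-4-one
Product: 18 (R)-5,7-bis(benzyloxy)-2-[4-(benzyloxy)-3-methoxyphenyl]-8-{1-[4-(benzyloxy)-3,5-dimethoxyphenyl]ethyl}-3-hydroxy-4H-chromen-4-one, via 3-lithioflavone 16 (not isolated), via C3 dimethyl boronate 17 (not isolated)
Conditions: LDA (1.5 equiv), THF, −78 °C; B(OMe)3 (3 equiv), −78 → 0 °C; AcOH, 30% aq H2O2, 0 °C → rt
Reagents that add atoms: hydrogen peroxide, OO (the C3 oxygen); lithium diisopropylamide, [Li]N(C(C)C)C(C)C (lithium only in 16); trimethyl borate, COB(OC)OC (boron and methoxy groups only in 17)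
Why: Carbonyl-assisted C3 deprotonation of a flavone with LDA, trapping with a borate and oxidative C–B to C–O migration form a known flavone-to-flavonol sequence, preferred here to dioxirane oxidation because it spares the tertiary diarylmethine C–H and the electron-rich rings, while LDA at −78 °C is kinetically too weak to remove that C–H, so the stereocentre holds.

**Step 9**
Reactants: 18 (R)-5,7-bis(benzyloxy)-2-[4-(benzyloxy)-3-methoxyphenyl]-8-{1-[4-(benzyloxy)-3,5-dimethoxyphenyl]ethyl}-3-hydroxy-4H-chromen-4-one
Product: 19 (R)-3,5,7-trihydroxy-2-(4-hydroxy-3-methoxyphenyl)-8-[1-(4-hydroxy-3,5-dimethoxyphenyl)ethyl]-4H-chromen-4-one (CNP0261887.1)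
Conditions: H2 (1 bar), palladium on carbon (10 wt % Pd), THF–MeOH 1:1, rt
Reagents that add atoms: none
Why: Catalytic hydrogenolysis cleaves the four benzylic C–O bonds, while the vinylogous-ester C2=C3 bond of the flavonol, the methyl ethers and the all-carbon diarylmethine centre are inert under one bar of hydrogen at room temperature.

**Compound list**
1 | 2,4,6-trihydroxyacetophenone | CC(=O)c1c(O)cc(O)cc1O | starting material
2 | 1-[2,4-bis(benzyloxy)-6-hydroxyphenyl]ethan-1-one | CC(=O)c1c(O)cc(OCc2ccccc2)cc1OCc1ccccc1 | intermediate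
3 | 4-bromo-2,6-dimethoxyphenol | COc1cc(Br)cc(OC)c1O | starting material
4 | 2-(benzyloxy)-5-bromo-1,3-dimethoxybenzene | COc1cc(Br)cc(OC)c1OCc1ccccc1 | intermediate
5 | [4-(benzyloxy)-3,5-dimethoxyphenyl]magnesium bromide | COc1cc([Mg]Br)cc(OC)c1OCc1ccccc1 | intermediate
6 | rac-3,5-bis(benzyloxy)-2-{1-[4-(benzyloxy)-3,5-dimethoxyphenyl]-1-hydroxyethyl}phenol | CC(O)(c1cc(OC)c(OCc2ccccc2)c(OC)c1)c1c(O)cc(OCc2ccccc2)cc1OCc1ccccc1 | intermediate
7 | 3,5-bis(benzyloxy)-2-{1-[4-(benzyloxy)-3,5-dimethoxyphenyl]ethenyl}phenol | C=C(c1cc(OC)c(OCc2ccccc2)c(OC)c1)c1c(O)cc(OCc2ccccc2)cc1OCc1ccccc1 | intermediate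
8 | (R)-3,5-bis(benzyloxy)-2-{1-[4-(benzyloxy)-3,5-dimethoxyphenyl]ethyl}phenol | Oc1cc(OCc2ccccc2)cc(OCc2ccccc2)c1[C@H](C)c1cc(OC)c(OCc2ccccc2)c(OC)c1 | intermediate
9 | (R)-3,5-bis(benzyloxy)-2-iodo-6-{1-[4-(benzyloxy)-3,5-dimethoxyphenyl]ethyl}phenol | Oc1c(I)c(OCc2ccccc2)cc(OCc2ccccc2)c1[C@H](C)c1cc(OC)c(OCc2ccccc2)c(OC)c1 | intermediate
10 | 4-(benzyloxy)-3-methoxybenzaldehyde | COc1cc(C=O)ccc1OCc1ccccc1 | starting material
11 | 1-(benzyloxy)-4-ethynyl-2-methoxybenzene | C#Cc1ccc(OCc2ccccc2)c(OC)c1 | intermediate
12 | carbon monoxide | [C-]#[O+] | starting material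
13 | (R)-1-(4,6-bis(benzyloxy)-3-{1-[4-(benzyloxy)-3,5-dimethoxyphenyl]ethyl}-2-hydroxyphenyl)-3-[4-(benzyloxy)-3-methoxyphenyl]prop-2-yn-1-one | COc1cc(C#CC(=O)c2c(OCc3ccccc3)cc(OCc3ccccc3)c([C@H](C)c3cc(OC)c(OCc4ccccc4)c(OC)c3)c2O)ccc1OCc1ccccc1 | intermediate
14 | (R)-1-(4,6-bis(benzyloxy)-3-{1-[4-(benzyloxy)-3,5-dimethoxyphenyl]ethyl}-2-hydroxyphenyl)-3-[4-(benzyloxy)-3-methoxyphenyl]-3-(diethylamino)prop-2-en-1-one (alkene geometry not fixed) | CCN(CC)C(=CC(=O)c1c(OCc2ccccc2)cc(OCc2ccccc2)c([C@H](C)c2cc(OC)c(OCc3ccccc3)c(OC)c2)c1O)c1ccc(OCc2ccccc2)c(OC)c1 | intermediate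
15 | (R)-5,7-bis(benzyloxy)-2-[4-(benzyloxy)-3-methoxyphenyl]-8-{1-[4-(benzyloxy)-3,5-dimethoxyphenyl]ethyl}-4H-chromen-4-one | COc1cc(-c2cc(=O)c3c(OCc4ccccc4)cc(OCc4ccccc4)c([C@H](C)c4cc(OC)c(OCc5ccccc5)c(OC)c4)c3o2)ccc1OCc1ccccc1 | intermediate
16 | 3-lithio derivative of flavone 15 | COc1cc(-c2oc3c([C@H](C)c4cc(OC)c(OCc5ccccc5)c(OC)c4)c(OCc4ccccc4)cc(OCc4ccccc4)c3c(=O)c2[Li])ccc1OCc1ccccc1 | intermediate
17 | dimethyl boronate at C3 of flavone 15 | COc1cc(-c2oc3c([C@H](C)c4cc(OC)c(OCc5ccccc5)c(OC)c4)c(OCc4ccccc4)cc(OCc4ccccc4)c3c(=O)c2B(OC)OC)ccc1OCc1ccccc1 | intermediate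
18 | (R)-5,7-bis(benzyloxy)-2-[4-(benzyloxy)-3-methoxyphenyl]-8-{1-[4-(benzyloxy)-3,5-dimethoxyphenyl]ethyl}-3-hydroxy-4H-chromen-4-one | COc1cc(-c2oc3c([C@H](C)c4cc(OC)c(OCc5ccccc5)c(OC)c4)c(OCc4ccccc4)cc(OCc4ccccc4)c3c(=O)c2O)ccc1OCc1ccccc1 | intermediate
19 | (R)-3,5,7-trihydroxy-2-(4-hydroxy-3-methoxyphenyl)-8-[1-(4-hydroxy-3,5-dimethoxyphenyl)ethyl]-4H-chromen-4-one | COc1cc(-c2oc3c([C@H](C)c4cc(OC)c(O)c(OC)c4)c(O)cc(O)c3c(=O)c2O)ccc1O | target

Total step count: 9. Longest linear sequence: 7 (step 1 or step 2, then steps 3, 4, 5, 7, 8, 9).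

**Steps most likely to fail**

**Step 7 (key step).**
- Risk: oxidative addition at the crowded, electron-rich C–I bond may be slow. That would open the way to reductive loss of iodine, to aminocarbonylation by the solvent, or to coupling without CO uptake followed by closure to a benzofuran.
- Fallback: the same three bonds are made stepwise, without palladium and without CO gas, setting out from 9 and 11.
- Alkyne 11 is deprotonated (n-BuLi, THF, −78 °C) to lithium [4-(benzyloxy)-3-methoxyphenyl]acetylide F1. This is acylated with N-methoxy-N-methylcarbamoyl chloride to the Weinreb alkynamide N-methoxy-N-methyl-3-[4-(benzyloxy)-3-methoxyphenyl]prop-2-ynamide F2.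
- Iodophenol 9 is treated with i-PrMgCl·LiCl (2.1 equiv, THF, −20 °C → rt), which deprotonates the phenol and then exchanges iodine for magnesium to give the C-magnesiated chloromagnesium phenoxide F3.
- Acylation of F3 by F2 comes back to the route at ynone 13, now isolated. Warming 13 with Et2NH in EtOH leads through 14 to flavone 15.

**Step 4.**
- Risk: facial selectivity may be poor because ring A carries substituents at both ortho positions and the chelate may form sluggishly. Turnover at the crowded alkene may also stall.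
- Fallback: racemic reduction and classical resolution, setting out from 7.
- Ionic hydrogenation (Et3SiH, CF3CO2H, CH2Cl2, −40 °C) should give the racemic phenol F4.
- Addition of F4 to (R)-1-phenylethyl isocyanate (DMAP, toluene, 60 °C) gives two diastereomers: the (R,R)-carbamate F5 and the (S,R)-carbamate F6. They are separated by crystallisation or chromatography.
- Methanolysis of F5 (K2CO3, MeOH–THF, rt) comes back to the route at 8.

**Step 5.**
- Risk: the iodinating agent may attack the position para to the hydroxyl, or a second iodination may follow the first.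
- Fallback: the iodine is introduced earlier, on the hydrogen-bonded ketone, setting out from 2. The preference for the position between OH and OR is well established for this class.
- I2 and HIO3 in aqueous EtOH should give 1-[4,6-bis(benzyloxy)-2-hydroxy-3-iodophenyl]ethan-1-one F7.
- Grignard reagent 5 is added under the conditions of step 3, but at −20 °C. Aryl-to-aryl iodine–magnesium exchange is slow on an electron-rich iodophenoxide, so the product should be the iodinated tertiary carbinol F8.
- PPTS dehydration of F8 gives the iodinated 1,1-diarylethene F9.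
- Hydrogenation under the conditions of step 4, which cationic rhodium bisphosphine catalysts carry out without touching aryl iodides, comes back to the route at 9.

**Further compounds**
F1 | step 7 | lithium [4-(benzyloxy)-3-methoxyphenyl]acetylide | [Li]C#Cc1ccc(OCc2ccccc2)c(OC)c1
F2 | step 7 | N-methoxy-N-methyl-3-[4-(benzyloxy)-3-methoxyphenyl]prop-2-ynamide | CON(C)C(=O)C#Cc1ccc(OCc2ccccc2)c(OC)c1
F3 | step 7 | C-magnesiated chloromagnesium phenoxide derived from 9 | Cl[Mg]Oc1c([Mg]Cl)c(OCc2ccccc2)cc(OCc2ccccc2)c1[C@H](C)c1cc(OC)c(OCc2ccccc2)c(OC)c1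
F4 | step 4 | rac-3,5-bis(benzyloxy)-2-{1-[4-(benzyloxy)-3,5-dimethoxyphenyl]ethyl}phenol | Oc1cc(OCc2ccccc2)cc(OCc2ccccc2)c1C(C)c1cc(OC)c(OCc2ccccc2)c(OC)c1
F5 | step 4 | aryl N-[(R)-1-phenylethyl]carbamate of (R)-8 | C[C@@H](NC(=O)Oc1cc(OCc2ccccc2)cc(OCc2ccccc2)c1[C@H](C)c1cc(OC)c(OCc2ccccc2)c(OC)c1)c1ccccc1
F6 | step 4 | aryl N-[(R)-1-phenylethyl]carbamate of the (S) enantiomer of 8 | C[C@@H](NC(=O)Oc1cc(OCc2ccccc2)cc(OCc2ccccc2)c1[C@@H](C)c1cc(OC)c(OCc2ccccc2)c(OC)c1)c1ccccc1
F7 | step 5 | 1-[4,6-bis(benzyloxy)-2-hydroxy-3-iodophenyl]ethan-1-one | CC(=O)c1c(O)c(I)c(OCc2ccccc2)cc1OCc1ccccc1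
F8 | step 5 | rac-3,5-bis(benzyloxy)-2-iodo-6-{1-[4-(benzyloxy)-3,5-dimethoxyphenyl]-1-hydroxyethyl}phenol | CC(O)(c1cc(OC)c(OCc2ccccc2)c(OC)c1)c1c(O)c(I)c(OCc2ccccc2)cc1OCc1ccccc1
F9 | step 5 | 3,5-bis(benzyloxy)-2-iodo-6-{1-[4-(benzyloxy)-3,5-dimethoxyphenyl]ethenyl}phenol | C=C(c1cc(OC)c(OCc2ccccc2)c(OC)c1)c1c(O)c(I)c(OCc2ccccc2)cc1OCc1ccccc1
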